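The ten-membered carbocycle is opened at C8–C9. In the target the C8 acyloxy carbon lies homoallylic, through C9, to the exocyclic C10=C14 methylene of that ring, so C9–C10(=C14) is read as a 2-substituted allyl unit added to a C8 aldehyde. One intramolecular Hosomi–Sakurai allylation closes the carbocycle, sets C8 with its free hydroxyl and creates the C10=C14 alkene. Its precursor is a seco aldehyde: the cis-fused γ-lactone (C6, C7, C11, C12) bearing the formyl group on C7 and, on C6, the C4=C5 alkene (C3 cis to C6, C15–OPMB), whose C3–C2 chain ends at the chiral-pool C1 silyl ether carrying the 2-(trimethylsilylmethyl)vinyl group.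

Key step: step 16

Remark: atom labels follow germacranolide numbering (C1 carbinol, C4=C5 with C15 on C4, C6–O and C12=O of the lactone, C7, C8, C9, C10=C14, C11=C13; side-chain atoms primed); TBS = tert-butyldimethylsilyl, TES = triethylsilyl, PMB = 4-methoxybenzyl; 17, 31–33, 37 and 38 are epimer mixtures at a centre that the next operation removes.

Step 1
Reactants: 1 prop-2-yn-1-ol
Product: 2 1-methoxy-4-[(prop-2-yn-1-yloxy)methyl]benzene
Conditions: NaH, 4-methoxybenzyl chloride, Bu4NI (cat.), THF/DMF, 0 °C → rt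
Reagents that add atoms: 4-methoxybenzyl chloride, COc1ccc(CCl)cc1
Why: Williamson etherification of the primary alkoxide with a benzylic chloride installs the PMB group that masks the future C15 oxygen until after the lactone methylenation.

Step 2
Reactants: 3 4-(benzyloxy)butanoic acid; 4 (S)-4-benzyloxazolidin-2-one
Product: 6 (S)-4-benzyl-3-[4-(benzyloxy)butanoyl]oxazolidin-2-one, via mixed pivalic anhydride 5 (not isolated)
Conditions: PivCl, Et3N, THF, −20 °C; then 4, LiCl, −20 °C → rt
Reagents that add atoms: none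
Why: N-acylation of the oxazolidinone by a mixed anhydride under LiCl/Et3N activation is the standard entry to an Evans imide, whose four acyl carbons become C6, C7, C11 and C12.

Step 3
Reactants: 6 imide
Product: 8 (S)-4-benzyl-3-[(R)-4-(benzyloxy)-2-(hydroxymethyl)butanoyl]oxazolidin-2-one, via chlorotitanium enolate 7 (not isolated)
Conditions: TiCl4, i-Pr2NEt, CH2Cl2, 0 °C; then 1,3,5-trioxane, TiCl4, 0 °C
Reagents that add atoms: 1,3,5-trioxane, C1OCOCO1
Why: Evans titanium-enolate hydroxymethylation, in which the chelated (Z)-enolate is attacked by TiCl4-activated formaldehyde on the face away from the benzyl group, adds C8 and sets C7 (R).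

Step 4
Reactants: 8 hydroxymethyl imide
Product: 9 (S)-4-benzyl-3-[(R)-4-(benzyloxy)-2-{[(triethylsilyl)oxy]methyl}butanoyl]oxazolidin-2-one
Conditions: Et3SiCl, imidazole, CH2Cl2, 0 °C
Reagents that add atoms: chlorotriethylsilane, CC[Si](Cl)(CC)CC
Why: Silylation of the primary C8 hydroxyl gives a TES ether that can later be removed beside a secondary TBS ether and a PMB ether.

Step 5
Reactants: 9 TES-protected imide
Product: 11 (R)-3-{[(triethylsilyl)oxy]methyl}dihydrofuran-2(3H)-one, via hydroxy imide 10 (not isolated)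
Conditions: H2 (1 atm), Pd/C, EtOAc, rt; filter; then Et3N, DMAP (cat.), CH2Cl2, rt
Reagents that add atoms: none
Why: Hydrogenolysis of the benzyl ether frees the C12 hydroxyl, which attacks the exocyclic imide carbonyl (5-exo-trig lactonisation) and expels the recoverable auxiliary without touching C7.

Step 6
Reactants: 2 PMB propargyl ether; 11 lactone
Product: 13 (R)-1-hydroxy-7-[(4-methoxybenzyl)oxy]-3-{[(triethylsilyl)oxy]methyl}hept-5-yn-4-one, via lithium acetylide 12 (not isolated)
Conditions: 2, n-BuLi, THF, −78 °C; then 11, −78 °C; aq. NH4Cl, −78 °C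
Reagents that add atoms: none
Why: Alkynyllithium addition to a lactone stops at the lithium hemiketalate at −78 °C, so the ynone (C6 ketone joined to C5≡C4–C15) is released only on quench and is not attacked twice.

Step 7
Reactants: 13 hydroxy ynone
Product: 14 (3R,4R)-7-[(4-methoxybenzyl)oxy]-3-{[(triethylsilyl)oxy]methyl}hept-5-yne-1,4-diol
Conditions: RuCl(p-cymene)[(R,R)-TsDPEN] (3 mol %), i-PrOH, rt
Reagents that add atoms: none
Why: Noyori asymmetric transfer hydrogenation of an alkynyl ketone should give the (R)-propargylic alcohol at C6 under catalyst control, and the base-free medium leaves the enolisable C7 centre and its β-silyloxy group intact.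

Step 8
Reactants: 14 propargylic diol
Product: 16 (3R,4R,5Z)-6-iodo-7-[(4-methoxybenzyl)oxy]-3-{[(triethylsilyl)oxy]methyl}hept-5-ene-1,4-diol, via sodium alkenylalanate 15 (not isolated)
Conditions: NaAlH2(OCH2CH2OMe)2, THF, 0 °C; EtOAc, −78 °C; then I2, THF, −78 → 0 °C
Reagents that add atoms: iodine, II
Why: Hydroxyl-directed trans-hydroalumination of the propargylic alcohol delivers hydride to C5 and aluminium to C4 within a five-membered alanate, and iodinolysis with retention gives the vinyl iodide with iodine cis to C6.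

Step 9
Reactants: 16 iodo diol
Product: 18 (4R,5R)-5-{(Z)-2-iodo-3-[(4-methoxybenzyl)oxy]prop-1-en-1-yl}-4-{[(triethylsilyl)oxy]methyl}dihydrofuran-2(3H)-one, via lactol 17 (not isolated)
Conditions: TEMPO (cat.), PhI(OAc)2, CH2Cl2, rt
Reagents that add atoms: none
Why: TEMPO/PhI(OAc)2 oxidative lactonisation is selective for the primary C12 alcohol, whose aldehyde is trapped by the C6 hydroxyl as a lactol and oxidised on to the cis-fused γ-lactone with both stereocentres untouched.

Step 10
Reactants: 19 (R)-3-hydroxydihydrofuran-2(3H)-one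
Product: 20 (R)-3-[(tert-butyldimethylsilyl)oxy]dihydrofuran-2(3H)-one
Conditions: t-BuMe2SiCl, imidazole, DMF, 0 °C → rt
Reagents that add atoms: tert-butyldimethylsilyl chloride, CC(C)(C)[Si](C)(C)Cl
Why: Silylation protects the carbinol of the chiral-pool lactone that supplies C1 (R), C2, C3 and C10, so C1 needs no remote stereocontrol later.

Step 11
Reactants: 20 silyloxy lactone
Product: 22 (R)-3-[(tert-butyldimethylsilyl)oxy]-4-[(trimethylsilyl)methyl]pent-4-en-1-ol, via bis(silylmethyl) carbinol 21 (not isolated)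
Conditions: Me3SiCH2MgCl, CeCl3, THF, −78 °C → rt; aq. NH4Cl; then SiO2, CH2Cl2, rt
Reagents that add atoms: (trimethylsilyl)methylmagnesium chloride, C[Si](C)(C)C[Mg]Cl
Why: Double addition of the weakly basic organocerium reagent to the lactone carbonyl followed by Peterson elimination of one β-hydroxysilane turns C10 into the 2-substituted allylsilane (C9, C14) without epimerising C1.

Step 12
Reactants: 22 hydroxy allylsilane
Product: 24 (R)-tert-butyl({5-iodo-2-[(trimethylsilyl)methyl]pent-1-en-3-yl}oxy)dimethylsilane, via mesylate 23 (not isolated)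
Conditions: MsCl, Et3N, CH2Cl2, 0 °C; then NaI, NaHCO3, acetone, 45 °C
Reagents that add atoms: sodium iodide, [Na+].[I-]
Why: Mesylation and Finkelstein displacement give the primary iodide without electrophilic iodine, which would attack the allylsilane.

Step 13
Reactants: 24 alkyl iodide; 18 iodo lactone
Product: 26 (4R,5S)-5-[(1E,5R)-5-(TBS-oxy)-2-(PMB-oxymethyl)-6-[(trimethylsilyl)methyl]hepta-1,6-dien-1-yl]-4-(TES-oxymethyl)dihydrofuran-2(3H)-one, via lithium borinate complex 25 (not isolated)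
Conditions: 24, 9-MeO-9-BBN, t-BuLi, Et2O/THF, −78 °C → rt; then 18, Pd(dppf)Cl2 (5 mol %), AsPh3, aq. K3PO4, DMF, rt
Reagents that add atoms: none
Why: B-alkyl Suzuki–Miyaura coupling, in which iodine–lithium exchange and capture by the borane give an alkyl borinate that couples with the vinyl iodide with retention of geometry, forms C3–C4 with C3 cis to C6.

Step 14
Reactants: 26 TES-protected seco lactone
Product: 27 (4R,5S)-5-[(1E,5R)-5-(TBS-oxy)-2-(PMB-oxymethyl)-6-[(trimethylsilyl)methyl]hepta-1,6-dien-1-yl]-4-(hydroxymethyl)dihydrofuran-2(3H)-one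
Conditions: PPTS (cat.), MeOH/CH2Cl2, 0 °C
Reagents that add atoms: none
Why: Acid-catalysed methanolysis removes the primary TES ether far faster than the hindered secondary TBS ether, and the PMB ether, lactone and allylsilane tolerate PPTS.

Step 15
Reactants: 27 seco alcohol
Product: 28 (2S,3S)-2-[(1E,5R)-5-(TBS-oxy)-2-(PMB-oxymethyl)-6-[(trimethylsilyl)methyl]hepta-1,6-dien-1-yl]-5-oxotetrahydrofuran-3-carbaldehyde
Conditions: Dess–Martin periodinane, NaHCO3, CH2Cl2, 0 °C
Reagents that add atoms: none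
Why: Dess–Martin oxidation gives the C8 aldehyde under buffered, base-free conditions that avoid epimerisation at C7 and β-elimination of the lactone oxygen; the aldehyde is used at once.

Step 16
Reactants: 28 seco allylsilane aldehyde
Product: 29 (1R,6S,7R,8S,4E)-1-(TBS-oxy)-8-hydroxy-15-(PMB-oxy)-13-norgermacra-4,10(14)-dien-12,6-olide
Conditions: BF3·OEt2 (3 equiv), 2,6-di-tert-butyl-4-methylpyridine, CH2Cl2 (1 mM), −78 °C; aq. NaHCO3
Reagents that add atoms: none
Why: BF3 binds the C8 aldehyde oxygen and the CH2 terminus of the 2-substituted allylsilane (future C9) adds to the activated carbonyl through an open transition state, giving a β-silyl cation at C10 that sheds Me3Si to fluoride and leaves the C10=C14 methylene and, after work-up, the free C8 hydroxyl. The closest known reaction type is the intramolecular Hosomi–Sakurai allylsilane–aldehyde cyclisation used to form carbocycles. The ten-membered ring closes in a 10-exo-trig mode at the aldehyde carbon, with the attacking alkene endocyclic to the new ring. The new C8 centre is governed by the adjacent C7 centre of the cis-fused lactone: in the Felkin–Anh arrangement the C7–C6 bond lies anti to the incoming C9 and the carbonyl oxygen sits next to C11, which with monodentate BF3 (no chelate to the lactone oxygen) should favour the 8S alcohol, with oxygen syn to C11 along C6–C7–C8–C9. The step needs aldehyde over lactone and allylsilane over the C4=C5 alkene (secured by the high nucleophilicity of the β-silyl alkene toward a BF3-bound aldehyde), ring closure over oligomerisation and protodesilylation (secured by high dilution, a hindered pyridine as proton trap, and the cis-lactone plus C3/C6-cis alkene that turn the chain ends toward each other), and retention of the C7 configuration (secured by −78 °C and the absence of base).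

Step 17
Reactants: 29 macrocyclic hydroxy lactone
Product: 32 (1R,6S,7R,8S,4E)-13-(dimethylamino)-1-(TBS-oxy)-8-hydroxy-15-(PMB-oxy)germacra-4,10(14)-dien-12,6-olide (C11 epimers), via silyl ketene acetal 30 (not isolated), via O-silylated Mannich base 31 (not isolated)
Conditions: Me3SiCl, LiN(i-Pr)2, THF, −78 °C; then CH2=NMe2+ I−, −78 °C → rt; aq. citric acid; NaHCO3
Reagents that add atoms: N,N-dimethylmethyleneiminium iodide, C=[N+](C)C.[I-]
Why: In situ silylation caps the C8 alkoxide (so it cannot move the lactone to C8) and converts the lactone into its silyl ketene acetal, which undergoes a Mukaiyama–Mannich reaction with the iminium salt at C11 before the acidic wash removes the O–SiMe3 group.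

Step 18
Reactants: 32 Mannich base
Product: 34 (1R,6S,7R,8S,4E)-1-(TBS-oxy)-8-hydroxy-15-(PMB-oxy)germacra-4,10(14),11(13)-trien-12,6-olide, via ammonium iodide 33 (not isolated)
Conditions: MeI, MeOH/CH2Cl2, rt; then NaHCO3, EtOAc/H2O, rt
Reagents that add atoms: none
Why: N-methylation creates a trimethylammonium leaving group β to the lactone carbonyl and mild base triggers E1cB (Hofmann-type) elimination to the C11=C13 methylene without exposing the C8 hydroxyl to strong base.

Step 19
Reactants: 35 (R)-4-hydroxydihydrofuran-2(3H)-one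
Product: 39 (R)-4-hydroxy-3-methylenedihydrofuran-2(3H)-one, via dilithium dianion 36 (not isolated), via amino lactone 37 (not isolated), via ammonium iodide 38 (not isolated)
Conditions: LiN(i-Pr)2 (2.2 equiv), THF, −78 → −40 °C; CH2=NMe2+ I−, −78 → 0 °C; AcOH; then MeI, MeOH, rt; then NaHCO3, CH2Cl2/H2O
Reagents that add atoms: N,N-dimethylmethyleneiminium iodide, C=[N+](C)C.[I-]
Why: In Fráter–Seebach-type dianion chemistry the β-alkoxide is too poor a leaving group to eliminate, so the enolate is aminomethylated and quaternisation–elimination gives the α-methylene lactone with the chiral-pool carbinol (future C3′, R) untouched.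

Step 20
Reactants: 39 hydroxy methylene lactone
Product: 42 (R)-3,4-bis[(tert-butyldimethylsilyl)oxy]-2-methylenebutanoic acid, via lithium carboxylate 40 (not isolated), via tris(silyl) ester 41 (not isolated)
Conditions: LiOH, THF/H2O, 0 °C; evaporate; t-BuMe2SiCl, imidazole, DMF, rt; then K2CO3, MeOH/THF/H2O, 0 °C; KHSO4 to pH 4
Reagents that add atoms: lithium hydroxide, [Li+].[OH-]; tert-butyldimethylsilyl chloride, CC(C)(C)[Si](C)(C)Cl
Why: Saponification opens the lactone, persilylation protects both hydroxyls and the carboxylate, and carbonate then cleaves only the labile silyl ester, so the acid cannot relactonise.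

Step 21
Reactants: 34 macrocyclic C8 alcohol; 42 side-chain acid
Product: 44 8-O-[(R)-3,4-bis(TBS-oxy)-2-methylenebutanoyl] ester of 34, via mixed aroyl anhydride 43 (not isolated)
Conditions: 42, 2,4,6-Cl3C6H2COCl, Et3N, toluene, rt; then 34, DMAP, toluene, rt
Reagents that add atoms: none
Why: Yamaguchi esterification through the mixed anhydride and DMAP acylates the hindered C8 secondary alcohol with retention and leaves both α-methylene carbonyl systems alone.

Step 22
Reactants: 44 PMB-protected ester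
Product: 45 15-hydroxy compound (PMB removed from 44)
Conditions: DDQ, CH2Cl2/pH 7 buffer, 0 °C
Reagents that add atoms: none
Why: Oxidative PMB cleavage by DDQ (benzylic hydride abstraction, then hydrolysis) frees the C15 hydroxyl and is orthogonal to the silyl ethers, esters and alkenes.

Step 23
Reactants: 45 C15 alcohol
Product: 46 15-acetate of 45
Conditions: Ac2O, pyridine, DMAP (cat.), CH2Cl2, 0 °C
Reagents that add atoms: acetic anhydride, CC(=O)OC(C)=O
Why: Acetylation of the only free hydroxyl, the primary allylic C15 alcohol, installs the acetate of the target.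

Step 24
Reactants: 46 tris-TBS acetate
Product: 47 CNP0245550.1
Conditions: HF·pyridine, pyridine, THF, 0 °C → rt
Reagents that add atoms: none
Why: Fluoride cleavage of the three TBS ethers under mildly acidic conditions releases C1–OH and the side-chain diol while sparing the acetate, the C8 ester and both Michael acceptors, with no base present that could lactonise the side chain.

Compound list
1 | prop-2-yn-1-ol | C#CCO | starting material
2 | 1-methoxy-4-[(prop-2-yn-1-yloxy)methyl]benzene | C#CCOCc1ccc(OC)cc1 | intermediate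
3 | 4-(benzyloxy)butanoic acid | OC(=O)CCCOCc1ccccc1 | starting material
4 | (S)-4-benzyloxazolidin-2-one | O=C1OC[C@H](Cc2ccccc2)N1 | starting material
5 | 4-(benzyloxy)butanoic pivalic anhydride | CC(C)(C)C(=O)OC(=O)CCCOCc1ccccc1 | intermediate (not isolated)
6 | (S)-4-benzyl-3-[4-(benzyloxy)butanoyl]oxazolidin-2-one | O=C(CCCOCc1ccccc1)N1C(=O)OC[C@@H]1Cc1ccccc1 | intermediate
7 | trichlorotitanium (Z)-enolate of 6 | Cl[Ti](Cl)(Cl)O/C(=C\CCOCc1ccccc1)N1C(=O)OC[C@@H]1Cc1ccccc1 | intermediate (not isolated)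
8 | (S)-4-benzyl-3-[(R)-4-(benzyloxy)-2-(hydroxymethyl)butanoyl]oxazolidin-2-one | O=C([C@@H](CO)CCOCc1ccccc1)N1C(=O)OC[C@@H]1Cc1ccccc1 | intermediate
9 | (S)-4-benzyl-3-[(R)-4-(benzyloxy)-2-{[(triethylsilyl)oxy]methyl}butanoyl]oxazolidin-2-one | O=C([C@@H](CO[Si](CC)(CC)CC)CCOCc1ccccc1)N1C(=O)OC[C@@H]1Cc1ccccc1 | intermediate
10 | (S)-4-benzyl-3-[(R)-4-hydroxy-2-{[(triethylsilyl)oxy]methyl}butanoyl]oxazolidin-2-one | O=C([C@@H](CO[Si](CC)(CC)CC)CCO)N1C(=O)OC[C@@H]1Cc1ccccc1 | intermediate (not isolated)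
11 | (R)-3-{[(triethylsilyl)oxy]methyl}dihydrofuran-2(3H)-one | O=C1OCC[C@@H]1CO[Si](CC)(CC)CC | intermediate
12 | lithium acetylide of 2 | [Li]C#CCOCc1ccc(OC)cc1 | intermediate (not isolated)
13 | (R)-1-hydroxy-7-[(4-methoxybenzyl)oxy]-3-{[(triethylsilyl)oxy]methyl}hept-5-yn-4-one | COc1ccc(COCC#CC(=O)[C@@H](CO[Si](CC)(CC)CC)CCO)cc1 | intermediate
14 | (3R,4R)-7-[(4-methoxybenzyl)oxy]-3-{[(triethylsilyl)oxy]methyl}hept-5-yne-1,4-diol | COc1ccc(COCC#C[C@H](O)[C@@H](CO[Si](CC)(CC)CC)CCO)cc1 | intermediate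
15 | sodium oxa-alanate of 14 (aluminium on C4, cis to C6; simplified representation) | [Na+].COCCO[Al-]1(OCCOC)O[C@H]([C@@H](CO[Si](CC)(CC)CC)CCO)C=C1COCc1ccc(OC)cc1 | intermediate (not isolated)
16 | (3R,4R,5Z)-6-iodo-7-[(4-methoxybenzyl)oxy]-3-{[(triethylsilyl)oxy]methyl}hept-5-ene-1,4-diol | COc1ccc(COC/C(I)=C/[C@H](O)[C@@H](CO[Si](CC)(CC)CC)CCO)cc1 | intermediate
17 | lactol of 18 (C12 hemiacetal, anomer mixture) | COc1ccc(COC/C(I)=C/[C@@H]2OC(O)C[C@@H]2CO[Si](CC)(CC)CC)cc1 | intermediate (not isolated)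
18 | (4R,5R)-5-{(Z)-2-iodo-3-[(4-methoxybenzyl)oxy]prop-1-en-1-yl}-4-{[(triethylsilyl)oxy]methyl}dihydrofuran-2(3H)-one | COc1ccc(COC/C(I)=C/[C@@H]2OC(=O)C[C@@H]2CO[Si](CC)(CC)CC)cc1 | intermediate
19 | (R)-3-hydroxydihydrofuran-2(3H)-one | O[C@@H]1CCOC1=O | starting material
20 | (R)-3-[(tert-butyldimethylsilyl)oxy]dihydrofuran-2(3H)-one | CC(C)(C)[Si](C)(C)O[C@@H]1CCOC1=O | intermediate
21 | (R)-3-[(tert-butyldimethylsilyl)oxy]-5-(trimethylsilyl)-4-[(trimethylsilyl)methyl]pentane-1,4-diol | C[Si](C)(C)CC(O)(C[Si](C)(C)C)[C@H](O[Si](C)(C)C(C)(C)C)CCO | intermediate (not isolated)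
22 | (R)-3-[(tert-butyldimethylsilyl)oxy]-4-[(trimethylsilyl)methyl]pent-4-en-1-ol | C[Si](C)(C)CC(=C)[C@H](O[Si](C)(C)C(C)(C)C)CCO | intermediate
23 | methanesulfonate of 22 | C[Si](C)(C)CC(=C)[C@H](O[Si](C)(C)C(C)(C)C)CCOS(C)(=O)=O | intermediate (not isolated)
24 | (R)-tert-butyl({5-iodo-2-[(trimethylsilyl)methyl]pent-1-en-3-yl}oxy)dimethylsilane | C[Si](C)(C)CC(=C)[C@H](O[Si](C)(C)C(C)(C)C)CCI | intermediate
25 | lithium B-alkyl-B-methoxy-9-borabicyclo[3.3.1]nonane ate complex from 24 | [Li+].CO[B-]1(CC[C@@H](O[Si](C)(C)C(C)(C)C)C(=C)C[Si](C)(C)C)C2CCCC1CCC2 | intermediate (not isolated)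
26 | (4R,5S)-5-[(1E,5R)-5-[(tert-butyldimethylsilyl)oxy]-2-{[(4-methoxybenzyl)oxy]methyl}-6-[(trimethylsilyl)methyl]hepta-1,6-dien-1-yl]-4-{[(triethylsilyl)oxy]methyl}dihydrofuran-2(3H)-one | C[Si](C)(C)CC(=C)[C@H](O[Si](C)(C)C(C)(C)C)CC/C(COCc1ccc(OC)cc1)=C\[C@@H]1OC(=O)C[C@@H]1CO[Si](CC)(CC)CC | intermediate
27 | (4R,5S)-5-[(1E,5R)-5-[(tert-butyldimethylsilyl)oxy]-2-{[(4-methoxybenzyl)oxy]methyl}-6-[(trimethylsilyl)methyl]hepta-1,6-dien-1-yl]-4-(hydroxymethyl)dihydrofuran-2(3H)-one | C[Si](C)(C)CC(=C)[C@H](O[Si](C)(C)C(C)(C)C)CC/C(COCc1ccc(OC)cc1)=C\[C@@H]1OC(=O)C[C@@H]1CO | intermediate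
28 | (2S,3S)-2-[(1E,5R)-5-[(tert-butyldimethylsilyl)oxy]-2-{[(4-methoxybenzyl)oxy]methyl}-6-[(trimethylsilyl)methyl]hepta-1,6-dien-1-yl]-5-oxotetrahydrofuran-3-carbaldehyde (key-step precursor) | C[Si](C)(C)CC(=C)[C@H](O[Si](C)(C)C(C)(C)C)CC/C(COCc1ccc(OC)cc1)=C\[C@@H]1OC(=O)C[C@@H]1C=O | intermediate
29 | (1R,6S,7R,8S,4E)-1-[(tert-butyldimethylsilyl)oxy]-8-hydroxy-15-[(4-methoxybenzyl)oxy]-13-norgermacra-4,10(14)-dien-12,6-olide (key-step product; lactone cis-fused at C6/C7) | C1C(=O)O[C@H]2/C=C(/COCc3ccc(OC)cc3)CC[C@@H](O[Si](C)(C)C(C)(C)C)C(=C)C[C@H](O)[C@@H]12 | intermediate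
30 | 8-O-trimethylsilyl ether and O-trimethylsilyl ketene acetal of 29 | C1=C(O[Si](C)(C)C)O[C@H]2/C=C(/COCc3ccc(OC)cc3)CC[C@@H](O[Si](C)(C)C(C)(C)C)C(=C)C[C@H](O[Si](C)(C)C)[C@@H]12 | intermediate (not isolated)
31 | 8-O-trimethylsilyl ether of 32 (C11 epimers) | CN(C)CC1C(=O)O[C@H]2/C=C(/COCc3ccc(OC)cc3)CC[C@@H](O[Si](C)(C)C(C)(C)C)C(=C)C[C@H](O[Si](C)(C)C)[C@@H]12 | intermediate (not isolated)
32 | (1R,6S,7R,8S,4E)-13-(dimethylamino)-1-[(tert-butyldimethylsilyl)oxy]-8-hydroxy-15-[(4-methoxybenzyl)oxy]germacra-4,10(14)-dien-12,6-olide (C11 epimers) | CN(C)CC1C(=O)O[C@H]2/C=C(/COCc3ccc(OC)cc3)CC[C@@H](O[Si](C)(C)C(C)(C)C)C(=C)C[C@H](O)[C@@H]12 | intermediate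
33 | N-methyl quaternary ammonium iodide of 32 | C[N+](C)(C)CC1C(=O)O[C@H]2/C=C(/COCc3ccc(OC)cc3)CC[C@@H](O[Si](C)(C)C(C)(C)C)C(=C)C[C@H](O)[C@@H]12.[I-] | intermediate (not isolated)
34 | (1R,6S,7R,8S,4E)-1-[(tert-butyldimethylsilyl)oxy]-8-hydroxy-15-[(4-methoxybenzyl)oxy]germacra-4,10(14),11(13)-trien-12,6-olide | C=C1C(=O)O[C@H]2/C=C(/COCc3ccc(OC)cc3)CC[C@@H](O[Si](C)(C)C(C)(C)C)C(=C)C[C@H](O)[C@@H]12 | intermediate
35 | (R)-4-hydroxydihydrofuran-2(3H)-one | O=C1C[C@@H](O)CO1 | starting material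
36 | dilithium alkoxide enolate of 35 | [Li]OC1=C[C@@H](O[Li])CO1 | intermediate (not isolated)
37 | (4R)-3-[(dimethylamino)methyl]-4-hydroxydihydrofuran-2(3H)-one (C3 epimers, mainly trans) | CN(C)CC1C(=O)OC[C@@H]1O | intermediate (not isolated)
38 | N-methyl quaternary ammonium iodide of 37 | C[N+](C)(C)CC1C(=O)OC[C@@H]1O.[I-] | intermediate (not isolated)
39 | (R)-4-hydroxy-3-methylenedihydrofuran-2(3H)-one | C=C1C(=O)OC[C@@H]1O | intermediate
40 | lithium (R)-3,4-dihydroxy-2-methylenebutanoate | [Li+].[O-]C(=O)C(=C)[C@@H](O)CO | intermediate (not isolated)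
41 | tert-butyldimethylsilyl (R)-3,4-bis[(tert-butyldimethylsilyl)oxy]-2-methylenebutanoate | CC(C)(C)[Si](C)(C)OC(=O)C(=C)[C@@H](O[Si](C)(C)C(C)(C)C)CO[Si](C)(C)C(C)(C)C | intermediate (not isolated)
42 | (R)-3,4-bis[(tert-butyldimethylsilyl)oxy]-2-methylenebutanoic acid | OC(=O)C(=C)[C@@H](O[Si](C)(C)C(C)(C)C)CO[Si](C)(C)C(C)(C)C | intermediate
43 | mixed anhydride of 42 and 2,4,6-trichlorobenzoic acid | O=C(OC(=O)c1c(Cl)cc(Cl)cc1Cl)C(=C)[C@@H](O[Si](C)(C)C(C)(C)C)CO[Si](C)(C)C(C)(C)C | intermediate (not isolated)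
44 | (1R,6S,7R,8S,4E)-8-{[(R)-3,4-bis(tert-butyldimethylsilyloxy)-2-methylenebutanoyl]oxy}-1-[(tert-butyldimethylsilyl)oxy]-15-[(4-methoxybenzyl)oxy]germacra-4,10(14),11(13)-trien-12,6-olide | C=C1C(=O)O[C@H]2/C=C(/COCc3ccc(OC)cc3)CC[C@@H](O[Si](C)(C)C(C)(C)C)C(=C)C[C@H](OC(=O)C(=C)[C@@H](O[Si](C)(C)C(C)(C)C)CO[Si](C)(C)C(C)(C)C)[C@@H]12 | intermediate
45 | 15-hydroxy analogue of 44 (PMB removed) | C=C1C(=O)O[C@H]2/C=C(/CO)CC[C@@H](O[Si](C)(C)C(C)(C)C)C(=C)C[C@H](OC(=O)C(=C)[C@@H](O[Si](C)(C)C(C)(C)C)CO[Si](C)(C)C(C)(C)C)[C@@H]12 | intermediate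
46 | 15-acetate of 45 (tris-TBS ether of the target) | C=C1C(=O)O[C@H]2/C=C(/COC(C)=O)CC[C@@H](O[Si](C)(C)C(C)(C)C)C(=C)C[C@H](OC(=O)C(=C)[C@@H](O[Si](C)(C)C(C)(C)C)CO[Si](C)(C)C(C)(C)C)[C@@H]12 | intermediate
47 | CNP0245550.1, (1R,6S,7R,8S,4E)-15-acetoxy-8-{[(R)-3,4-dihydroxy-2-methylenebutanoyl]oxy}-1-hydroxygermacra-4,10(14),11(13)-trien-12,6-olide | C=C1C(=O)O[C@H]2/C=C(/COC(C)=O)CC[C@@H](O)C(=C)C[C@H](OC(=O)C(=C)[C@@H](O)CO)[C@@H]12 | target

Total step count: 24. Longest linear sequence: 18 steps (steps 2–9, 13–18, 21–24).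

Steps most likely to fail

Step 16 (key step). At the dilution needed, ring closure may be slower than protodesilylation of the allylsilane or intermolecular allylation, and attack on the C8 carbonyl may show poor facial selectivity. The fallback replaces the allylsilane by an allylchromium nucleophile for the same C8–C9 bond and sets out from 26. Bromodesilylation with NBS (propylene oxide, CH2Cl2, −78 °C), which the β-silyl alkene should undergo faster than the other alkenes, would give the allylic bromide F1. PPTS in MeOH would then free the bromo alcohol F2, and buffered Dess–Martin oxidation would give the bromo aldehyde F3. Slow addition of F3 to CrCl2 in THF (intramolecular Nozaki–Hiyama–Kishi-type allylation through a closed transition state) would close the ten-membered ring and come back to the route at 29.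

Step 8. The alkenylalanate may lose the neighbouring PMB-oxy group by β-elimination to an allene, the TES group may migrate between the alkoxides, or iodinolysis may be incomplete. The fallback is a hydride-free, hydroxyl-directed trans-hydrostannation and sets out from 14. TEMPO/PhI(OAc)2 would give the alkynyl lactone F4, and DDQ would free the propargylic alcohol F5. [Cp*RuCl]4-catalysed addition of Bu3SnH, directed by the free C15 hydroxyl, would place tin on C4 trans to the new C5–H and give the alkenylstannane F6. I2 would give the iodo allylic alcohol F7, and 4-methoxybenzyl trichloroacetimidate with catalytic camphorsulfonic acid would come back to the route at 18.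

Step 17. Enolisation and silylation of the lactone inside the macrocycle may be incomplete, or the C8 oxygen, if not capped in time, may attack the lactone carbonyl and move the lactone to C8. The fallback is a condensation that needs no strong base and sets out from 29. Et3SiCl and imidazole would give the C8 triethylsilyl ether F8, and heating with tert-butoxybis(dimethylamino)methane in toluene would give the enamino lactone F9. Reduction with i-Bu2AlH at −78 °C and work-up on silica gel would give the silyl-protected α-methylene lactone F10, and PPTS in MeOH would remove the TES group and come back to the route at 34.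

Further compounds
F1 | step 16 | allylic bromide from 26 (CH2Br and =CH2 on C10, C8–OTES) | BrCC(=C)[C@H](O[Si](C)(C)C(C)(C)C)CC/C(COCc1ccc(OC)cc1)=C\[C@@H]1OC(=O)C[C@@H]1CO[Si](CC)(CC)CC
F2 | step 16 | bromo alcohol (C8–OH) | BrCC(=C)[C@H](O[Si](C)(C)C(C)(C)C)CC/C(COCc1ccc(OC)cc1)=C\[C@@H]1OC(=O)C[C@@H]1CO
F3 | step 16 | bromo aldehyde (C8 formyl) | BrCC(=C)[C@H](O[Si](C)(C)C(C)(C)C)CC/C(COCc1ccc(OC)cc1)=C\[C@@H]1OC(=O)C[C@@H]1C=O
F4 | step 8 | (4R,5R)-5-{3-[(4-methoxybenzyl)oxy]prop-1-yn-1-yl}-4-{[(triethylsilyl)oxy]methyl}dihydrofuran-2(3H)-one | COc1ccc(COCC#C[C@@H]2OC(=O)C[C@@H]2CO[Si](CC)(CC)CC)cc1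
F5 | step 8 | (4R,5R)-5-(3-hydroxyprop-1-yn-1-yl)-4-{[(triethylsilyl)oxy]methyl}dihydrofuran-2(3H)-one | OCC#C[C@@H]1OC(=O)C[C@@H]1CO[Si](CC)(CC)CC
F6 | step 8 | (4R,5R)-5-[(Z)-3-hydroxy-2-(tributylstannyl)prop-1-en-1-yl]-4-{[(triethylsilyl)oxy]methyl}dihydrofuran-2(3H)-one | OC/C(=C/[C@@H]1OC(=O)C[C@@H]1CO[Si](CC)(CC)CC)[Sn](CCCC)(CCCC)CCCC
F7 | step 8 | (4R,5R)-5-[(Z)-3-hydroxy-2-iodoprop-1-en-1-yl]-4-{[(triethylsilyl)oxy]methyl}dihydrofuran-2(3H)-one | OC/C(I)=C/[C@@H]1OC(=O)C[C@@H]1CO[Si](CC)(CC)CC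
F8 | step 17 | 8-O-triethylsilyl ether of 29 | C1C(=O)O[C@H]2/C=C(/COCc3ccc(OC)cc3)CC[C@@H](O[Si](C)(C)C(C)(C)C)C(=C)C[C@H](O[Si](CC)(CC)CC)[C@@H]12
F9 | step 17 | 13-(dimethylamino)-11(13)-ene (enamino lactone) of F8 | CN(C)C=C1C(=O)O[C@H]2/C=C(/COCc3ccc(OC)cc3)CC[C@@H](O[Si](C)(C)C(C)(C)C)C(=C)C[C@H](O[Si](CC)(CC)CC)[C@@H]12
F10 | step 17 | 8-O-triethylsilyl ether of 34 | C=C1C(=O)O[C@H]2/C=C(/COCc3ccc(OC)cc3)CC[C@@H](O[Si](C)(C)C(C)(C)C)C(=C)C[C@H](O[Si](CC)(CC)CC)[C@@H]12
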